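The O1–C2(CH3)2 unit of the 2,2-dimethyl-2H-pyran ring is read as acetone, held between the vinylic carbon C3 and the enol-ether carbon C8a of the cyclohexadienone ring (a vinylogous ester). In one operation a cis-alkenyllithium on the quaternary carbon C4a adds to acetone, and the resulting tertiary alkoxide closes the pyran by addition–elimination at C8a, expelling a methoxy group installed as a temporary activator. The precursor is a dearomatised acylphloroglucinol, a 6-[(Z)-2-iodoethenyl]-5-methoxycyclohexa-2,4-dienone. Its quaternary stereocentre is set by a catalyst-controlled, desymmetrising ethynylation of mirror-symmetric 4-O-methyldeoxycohumulone.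

Key step: step 7

Numbering: atom labels refer to the chromene numbering of the target (O1, C2, C3, C4, C4a, C5 to C8, C8a); the target stereocentre C4a is (R).

Remark: the sense of induction in step 4 cannot be predicted safely. Whichever pseudo-enantiomer of the catalyst is found to give the (R)-dienone would be used.

Step 1
Reactants: 1 phloroglucinol; 2 isobutyryl chloride
Product: 3 2-methyl-1-(2,4,6-trihydroxyphenyl)propan-1-one (phlorisobutyrophenone)
Conditions: AlCl3 (4 equiv), PhNO2, 23 → 65 °C; ice/aq. HCl
Reagents that add atoms: none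
Why: Friedel–Crafts C-acylation of the electron-rich arene should stop after one acyl group because the ketone deactivates the ring.

Step 2
Reactants: 3 phlorisobutyrophenone; 4 prenyl bromide (2.1 equiv)
Product: 5 1-[2,4,6-trihydroxy-3,5-bis(3-methylbut-2-en-1-yl)phenyl]-2-methylpropan-1-one (deoxycohumulone)
Conditions: 10% aq. KOH, 0 °C, argon
Reagents that add atoms: none
Why: C-allylation of the ambident phloroglucinol polyanion in water should place one prenyl group on each free ring carbon, with stoichiometry and low temperature holding back a third, dearomatising alkylation.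

Step 3
Reactants: 5 deoxycohumulone
Product: 6 1-[2,6-dihydroxy-4-methoxy-3,5-bis(3-methylbut-2-en-1-yl)phenyl]-2-methylpropan-1-one (4-O-methyldeoxycohumulone)
Conditions: Me3SiCHN2 (1.05 equiv), toluene/MeOH 4:1, 0 °C
Reagents that add atoms: trimethylsilyldiazomethane, C[Si](C)(C)C=[N+]=[N-]
Why: Diazoalkane O-methylation should pick the 4-OH, the most acidic hydroxyl and the only one not held in a hydrogen bond to the ketone, which keeps the molecule mirror-symmetric.

Step 4
Reactants: 6 4-O-methyldeoxycohumulone; 7 1-[(trimethylsilyl)ethynyl]-1,2-benziodoxol-3(1H)-one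
Product: 8 (6R)-6-ethynyl-3-hydroxy-5-methoxy-4,6-bis(3-methylbut-2-en-1-yl)-2-(2-methylpropanoyl)cyclohexa-2,4-dien-1-one
Conditions: N-(9-anthracenylmethyl)-O-allylcinchonidinium or -cinchoninium bromide (10 mol%; pseudo-enantiomer chosen for the 6R configuration), KF (3 equiv), toluene, −40 °C, argon
Reagents that add atoms: none
Why: Proposed new method: the chiral ammonium cation pairs with the phenoxide of mirror-symmetric 6 and directs one of the two enantiotopic faces of a prenyl-bearing ring carbon onto the beta carbon of the ethynylbenziodoxolone released from 7 by fluoride, after which loss of 2-iodobenzoate and a 1,2-hydrogen shift of the alkylidene carbene give the terminal alkyne and the quaternary stereocentre, whose configuration is fixed by the catalyst; the closest known reaction types are the phase-transfer-catalysed enantioselective alkynylation of cyclic beta-keto esters with this reagent and the phase-transfer-catalysed desymmetrising alkylative dearomatisation of 3,5-diprenylated acylphloroglucinols.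

Step 5
Reactants: 8 ethynyl dienone
Product: 9 (6R)-3-hydroxy-6-(iodoethynyl)-5-methoxy-4,6-bis(3-methylbut-2-en-1-yl)-2-(2-methylpropanoyl)cyclohexa-2,4-dien-1-one
Conditions: LiN(iPr)2 (2.2 equiv), THF, −78 °C; I2 (1.0 equiv), −78 °C; aq. Na2S2O3/NH4Cl
Reagents that add atoms: iodine, II
Why: Iodination of a lithium acetylide should be clean because the acidic enol is masked as its lithium enolate and the acetylide consumes the single equivalent of iodine faster than any alkene can.

Step 6
Reactants: 9 iodoalkyne
Product: 10 (6R)-3-hydroxy-6-[(Z)-2-iodoethenyl]-5-methoxy-4,6-bis(3-methylbut-2-en-1-yl)-2-(2-methylpropanoyl)cyclohexa-2,4-dien-1-one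
Conditions: 2-nitrobenzenesulfonylhydrazide (2.5 equiv), Et3N, THF/iPrOH, 23 °C
Reagents that add atoms: none
Why: Diimide reduction delivers both hydrogens to the same face of the 1-iodoalkyne and should give the (Z)-iodoalkene, while the tri- and tetrasubstituted alkenes react far more slowly.

Step 7
Reactants: 10 (Z)-iodoalkene; 11 acetone (3 equiv)
Product: 14 (4aR)-7-hydroxy-2,2-dimethyl-4a,8-bis(3-methylbut-2-en-1-yl)-6-(2-methylpropanoyl)-2H-chromen-5(4aH)-one, via alkenyllithium 12 (not isolated), via lithium alkoxide 13 (not isolated)
Conditions: LiN(SiMe3)2 (1.0 equiv), THF/Et2O, −78 °C; t-BuLi (2.1 equiv), −78 °C, 10 min; acetone, −78 → 0 °C; then DMPU, 23 → 45 °C; aq. NH4Cl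
Reagents that add atoms: none
Why: After the acidic enol is masked as its lithium enolate, iodine–lithium exchange gives the (Z)-alkenyllithium 12 with retention, its 1,2-addition to acetone forms the C3–C2 bond, and on warming the tertiary alkoxide 13 attacks C8a (beta carbon of the enone C8a=C8–C7=O) and expels methoxide, forming the O1–C8a bond. The closest known reaction type is the anionic tandem in which an ortho-functionalised aryl- or alkenyllithium adds to a ketone and the alkoxide then closes a ring by addition–elimination (phthalide, butenolide and chromene syntheses; alkoxy exchange at vinylogous esters). The pyran ring closes by a 6-exo-trig oxa-Michael addition followed by beta-elimination, that is, nucleophilic vinylic substitution. No stereocentre is created: C4a is quaternary and already set, and the cis geometry of C3=C4 needed for ring closure is carried through because alkenyllithiums are configurationally stable at −78 °C. Chemoselectivity rests on the enolate, which shields the ring and acyl carbonyls from the organolithium; regioselectivity rests on C8a being the only carbon within reach of the alkoxide that carries a leaving group, since attack at C5 is reversible and unproductive.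

Compound list
1 | phloroglucinol (benzene-1,3,5-triol) | Oc1cc(O)cc(O)c1 | starting material
2 | isobutyryl chloride | CC(C)C(Cl)=O | starting material
3 | 2-methyl-1-(2,4,6-trihydroxyphenyl)propan-1-one | CC(C)C(=O)c1c(O)cc(O)cc1O | intermediate
4 | prenyl bromide (1-bromo-3-methylbut-2-ene) | CC(C)=CCBr | starting material
5 | 1-[2,4,6-trihydroxy-3,5-bis(3-methylbut-2-en-1-yl)phenyl]-2-methylpropan-1-one | CC(C)C(=O)c1c(O)c(CC=C(C)C)c(O)c(CC=C(C)C)c1O | intermediate
6 | 1-[2,6-dihydroxy-4-methoxy-3,5-bis(3-methylbut-2-en-1-yl)phenyl]-2-methylpropan-1-one | CC(C)C(=O)c1c(O)c(CC=C(C)C)c(OC)c(CC=C(C)C)c1O | intermediate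
7 | 1-[(trimethylsilyl)ethynyl]-1,2-benziodoxol-3(1H)-one | C[Si](C)(C)C#CI1OC(=O)c2ccccc12 | starting material
8 | (6R)-6-ethynyl-3-hydroxy-5-methoxy-4,6-bis(3-methylbut-2-en-1-yl)-2-(2-methylpropanoyl)cyclohexa-2,4-dien-1-one | CC(C)=CCC1=C(OC)[C@](C#C)(CC=C(C)C)C(=O)C(C(=O)C(C)C)=C1O | intermediate
9 | (6R)-3-hydroxy-6-(iodoethynyl)-5-methoxy-4,6-bis(3-methylbut-2-en-1-yl)-2-(2-methylpropanoyl)cyclohexa-2,4-dien-1-one | CC(C)=CCC1=C(OC)[C@](C#CI)(CC=C(C)C)C(=O)C(C(=O)C(C)C)=C1O | intermediate
10 | (6R)-3-hydroxy-6-[(Z)-2-iodoethenyl]-5-methoxy-4,6-bis(3-methylbut-2-en-1-yl)-2-(2-methylpropanoyl)cyclohexa-2,4-dien-1-one | CC(C)=CCC1=C(OC)[C@](/C=C\I)(CC=C(C)C)C(=O)C(C(=O)C(C)C)=C1O | intermediate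
11 | acetone | CC(C)=O | starting material
12 | lithium enolate of the (6R)-6-[(Z)-2-lithioethenyl] dienone (iodine of 10 replaced by lithium) | CC(C)=CCC1=C(OC)[C@](/C=C\[Li])(CC=C(C)C)C(=O)C(C(=O)C(C)C)=C1O[Li] | intermediate
13 | dilithium salt of (6R)-3-hydroxy-6-[(Z)-3-hydroxy-3-methylbut-1-en-1-yl]-5-methoxy-4,6-bis(3-methylbut-2-en-1-yl)-2-(2-methylpropanoyl)cyclohexa-2,4-dien-1-one | CC(C)=CCC1=C(OC)[C@](/C=C\C(C)(C)O[Li])(CC=C(C)C)C(=O)C(C(=O)C(C)C)=C1O[Li] | intermediate
14 | (4aR)-7-hydroxy-2,2-dimethyl-4a,8-bis(3-methylbut-2-en-1-yl)-6-(2-methylpropanoyl)-2H-chromen-5(4aH)-one | CC(C)=CCC1=C2OC(C)(C)C=C[C@@]2(CC=C(C)C)C(=O)C(C(=O)C(C)C)=C1O | target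

Total steps: 7. Longest linear sequence: 7 steps (1 to 14).

Steps most likely to fail

Step 4. Discrimination between the two enantiotopic faces of the reacting ring carbon may be poor, and the electron-rich phenoxide may be oxidised by the iodine reagent instead of being alkynylated. The fallback sets out from 6 and uses the known fluoride-triggered ethynylation of stabilised enolates without a chiral catalyst (7, Bu4NF, THF, −78 °C), which should give the racemic ethynyl dienone F1. Its acidic enol would then be resolved by fractional crystallisation with a chiral amine, shown here as the 1-phenylethylammonium salt F2 of the (R)-acid; the amine enantiomer that gives the less soluble salt with the (R)-acid would be chosen by screening. Acidification of F2 returns the route to 8.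

Step 7. The ring closure may stall because the enolate charge lowers the electrophilicity of C8a, and proton transfer from acetone to the alkenyllithium may compete with addition. The fallback sets out from 8 and forms the two bonds in separate known steps. Double deprotonation with LiN(iPr)2 and addition of the acetylide to acetone 11 should give the propargylic alcohol F3. Semihydrogenation over Pb-poisoned Pd/CaCO3 with quinoline should give the (Z)-allylic alcohol F4. Alkoxy exchange at the vinylogous ester with pyridinium p-toluenesulfonate in toluene at 60 °C, with loss of methanol, would return to the route at 14.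

Step 5. Electrophilic iodine may be captured by a prenyl double bond with ring closure by the neighbouring enolate oxygen (iodoetherification) instead of reacting with the acetylide. The fallback sets out from 8 and avoids electrophilic iodine altogether. Radical hydrostannylation with Ph3SnH and catalytic Et3B at −78 °C, where hydrogen transfer to the stannylvinyl radical is kinetically anti, should give the (Z)-alkenylstannane F5 in one step. Under the conditions of step 7, with PhLi in place of t-BuLi, tin–lithium exchange would deliver the alkenyllithium, and the route is rejoined at 12.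

Further compounds
F1 | step 4 | racemic 6-ethynyl-3-hydroxy-5-methoxy-4,6-bis(3-methylbut-2-en-1-yl)-2-(2-methylpropanoyl)cyclohexa-2,4-dien-1-one | CC(C)=CCC1=C(OC)C(C#C)(CC=C(C)C)C(=O)C(C(=O)C(C)C)=C1O
F2 | step 4 | 1-phenylethylammonium enolate of the (6R)-ethynyl dienone (one amine enantiomer; the SMILES omits its configuration) | CC(C)=CCC1=C(OC)[C@](C#C)(CC=C(C)C)C(=O)C(C(=O)C(C)C)=C1[O-].CC([NH3+])c1ccccc1
F3 | step 7 | (6R)-3-hydroxy-6-(3-hydroxy-3-methylbut-1-yn-1-yl)-5-methoxy-4,6-bis(3-methylbut-2-en-1-yl)-2-(2-methylpropanoyl)cyclohexa-2,4-dien-1-one | CC(C)=CCC1=C(OC)[C@](C#CC(C)(C)O)(CC=C(C)C)C(=O)C(C(=O)C(C)C)=C1O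
F4 | step 7 | (6R)-3-hydroxy-6-[(Z)-3-hydroxy-3-methylbut-1-en-1-yl]-5-methoxy-4,6-bis(3-methylbut-2-en-1-yl)-2-(2-methylpropanoyl)cyclohexa-2,4-dien-1-one | CC(C)=CCC1=C(OC)[C@](/C=C\C(C)(C)O)(CC=C(C)C)C(=O)C(C(=O)C(C)C)=C1O
F5 | step 5 | (6R)-3-hydroxy-5-methoxy-4,6-bis(3-methylbut-2-en-1-yl)-2-(2-methylpropanoyl)-6-[(Z)-2-(triphenylstannyl)ethenyl]cyclohexa-2,4-dien-1-one | CC(C)=CCC1=C(OC)[C@](/C=C\[Sn](c2ccccc2)(c2ccccc2)c2ccccc2)(CC=C(C)C)C(=O)C(C(=O)C(C)C)=C1O
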